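- Read each flask through one time, the pseudo-first-order lifetime: the time in which [starting material] falls by a factor e at a fixed catalyst charge, so that, as long as the decay stays first-order, the share turned by time t is one minus exp(−t/lifetime).

| flask | starting material | free catalyst | time |
|---|---|---|---|
| Wednesday's | 50.0 mM | 1.00 mM |  |
| Thursday's | 75.0 mM | 1.00 mM |  |
| Tuesday's | 50.0 mM | 1.50 mM |  |
| Monday's | 120 mM | 1.00 mM | 47 min |

| Wednesday's run: time / min | Wednesday's run: [product] / mM | Thursday's run: time / min | Thursday's run: [product] / mM | Tuesday's run: time / min | Tuesday's run: [product] / mM |
|---|---|---|---|---|---|
| 3.6 | 3.3 | 3.6 | 5.8 | 3.6 | 7.7 |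
| 11 | 11.2 | 11 | 16.3 | 11 | 19.9 |
| 21 | 18.7 | 21 | 27.5 | 21 | 29.2 |
| 33 | 25.7 | 33 | 38.6 | 33 | 36.2 |
| 47 | 31.7 | 47 | 48.5 | 47 | 40.8 |

(scatter of a reading: 0.3 mM)

* the exponent of [starting material] in the starting rate at the charge of the Wednesday's run (at the point where two percent of the starting material have become product) (one fixed amount of product, the same in the runs compared)
* the exponent of [free catalyst] in the starting rate at the charge of the Wednesday's run (at the point where two percent of the starting material have become product)
* product in the Monday's run at 47 min, as a share of the starting material charged

- Overall: starting material -> product, with free catalyst as catalyst.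
- Constant volume, constant temperature.
- A reading of a species includes what of it is bound.
- An order is taken over about fifteen percent of the charge, up and down.

- Thursday's flask, the simulated charge nearest to Monday's, has turned 48.5 mM of 75.0 mM at 47 min, which gives a lifetime of 45.2 min.
- Wednesday's flask, with the same catalyst charge and less starting material, gives 46.8 min from its last reading, which is close to Thursday's, so these readings show a lifetime that barely moves with the charge of starting material.
- Tuesday's flask, at 1.50 mM of free catalyst and otherwise charged as Wednesday's, gives a shorter lifetime of 27.8 min, so Thursday's lifetime, not Tuesday's, is carried to Monday's flask, which holds 1.00 mM of free catalyst as Thursday's does.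
- Two times therefore remain for Monday's flask, the lifetime and the asked 47 min, and their ratio of 1.04 gives a reckoned share of 64.7%, assuming that the lifetime holds up to 120 mM.
- The forecast puts that share lower, at 63.5% (range 58% to 67%); it gives 1 for the exponent of [starting material] (range 0.85 to 1.15) and 1.85 for that of [free catalyst] (range 1.6 to 2.2), and it finds “no sign of saturation”.
- Monday's flask gives 62.0% of its charge at 47 min, 2.7 percentage points below the reckoned share, while at the charge of Wednesday's flask the exponents in the starting rate come to 0.95 for [starting material] and 2.4 for [free catalyst], the second above the forecast's high end.

    free catalyst + starting material ⇌ catalyst-substrate complex, settled at all times (275.0 L mol⁻¹)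
    catalyst-substrate complex + starting material ⇌ doubly bound catalyst, settled at all times (7.240 L mol⁻¹)
    doubly bound catalyst → product + catalyst-substrate complex (11.58 min⁻¹)
    2 free catalyst ⇌ resting dimer, settled at all times (24900 L mol⁻¹)
    free catalyst + impurity → spent catalyst

- Monday's share corresponds to a lifetime of 48.6 min, longer than Thursday's.
- In Wednesday's flask, Thursday's lifetime puts a quarter of the charge at 13.0 min, and the simulated time is 12.8 min.

The runs stem from a simulated flask from invented constants, and the scatter is random.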